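**Remark on the target:** coelenterazine (usual spelling) is 8-benzyl-2-(4-hydroxybenzyl)-6-(4-hydroxyphenyl)imidazo[1,2-a]pyrazin-3(7H)-one; it has no stereogenic centre or stereogenic double bond, so the L descriptors below only identify commercial building blocks. A check of the key-step acid and triacetate atom by atom against this skeleton turned up no structural error.

**Assumption:** 4-(benzyloxy)phenylglyoxal is bought as its hydrate 2; were a supply lacking, it is one SeO2 (Riley) oxidation away from 4'-(benzyloxy)acetophenone.

## Structural features

Compound 13 is a bicyclic imidazo[1,2-a]pyrazin-3(7H)-one: a five-membered imidazolone (N1, C2, C3, N4, C8a) fused along the N4–C8a bond to a six-membered dihydropyrazine-type ring (N4, C5, C6, N7, C8, C8a). Three appendages sit on this core: a 4-hydroxybenzyl group on C2, a 4-hydroxyphenyl group on C6 and a benzyl group on C8, while C5 carries hydrogen and N7 the mobile proton. There is no stereocentre, hence no neighbouring stereocentres to relate; the only isomerism is prototropic (7H-one, 2H-one and 3-hydroxy forms). The fragile part is the electron-rich 3-oxo/3-hydroxy core, which takes up O2 at C2, above all as its anion in basic aprotic media, and is then cleaved with loss of CO2; the two phenols add polarity and further sensitivity to oxidation. The real difficulty is therefore not the carbon skeleton. It lies in placing benzyl and aryl unambiguously at C8 and C6 of the pyrazine, and in closing the imidazolone at exactly the right oxidation level while the free luciferin appears only in the last operation. The key step exploits the fact that N1–C2(CH2Ar)–C3(=O) is a complete tyrosine unit whose nitrogen sits on C8a, so that N1–C8a–N4 is an amidine and the carboxyl carbon lies five atoms from ring nitrogen N4. Acylation of N4 by that carboxyl (bond N4–C3) closes the five-membered ring, and the enol of the new ring is an aromatic ten-π-electron imidazo[1,2-a]pyrazine that can be capped as an acetate.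

## Logic of the disconnections

**13 ⇒ 11.** The three O–acetyl bonds (at O3 and at both phenolic oxygens) are cut. The reason is handling: 13 is oxygen-sensitive and awkward to purify, whereas 11 is a fully aromatic, non-enolisable ester that can be chromatographed and stored. Purification moves to a robust compound. The demand on the forward step is deacylation without base and without oxygen, which points to acid-catalysed ethanolysis under argon.

**11 ⇒ 8.** The N4–C3 bond is cut, together with the three acetyl groups that the same flask installs. In 8, C2 is at the amine level and the pyrazine is aromatic, which together equal the oxidation level of 13, so ring closure is a plain dehydration with no oxidant and no labile ketoaldehyde. The bicycle is reduced to a monocyclic aromatic pyrazine carrying an intact amino acid. The forward step must activate the carboxyl so that ring nitrogen N4, not the exocyclic nitrogen or a second molecule, is acylated, and it must trap the oxygen-sensitive enol at once.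

**8 ⇒ 7.** Three O–CH2Ph bonds are cut. Both phenols and the acid must be masked during a basic palladium coupling: a free phenoxide would compete for the heteroaryl chloride and a free acid would bind the catalyst. Benzyl on all three positions is the one mask that falls in a single neutral operation leaving no salts; a methyl ether and methyl ester would instead need BBr3 followed by a separate saponification. One step replaces two. The demand is that hydrogenolysis spare the C–C-bound benzyl group at C8 and the pyrazine ring.

**7 ⇒ 5 + 6.** The aryl C–N bond N1–C8a is cut. This splits the molecule into a heteroaryl chloride and a purchasable, fully protected amino ester, so almost half of the atoms arrive in one convergent step. The forward step must couple a hindered α-branched primary amine with an only moderately activated 2-chloroazine without harming the ester, which calls for palladium/bisphosphine catalysis with a weak base. Configurational integrity is not required.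

**5 ⇒ 4.** The C8a–Cl bond is exchanged for the lactam C=O. The chloride is the activated form of a pyrazinone, and the pyrazinone is what a ring synthesis delivers directly. The demand is deoxychlorination that leaves the aryl benzyl ether intact.

**4 ⇒ 1 + 2.** The two ring C–N bonds N7–C6 and N4–C5 (numbering of 13) are cut. Both form by carbonyl condensation, so the whole trisubstituted pyrazine, already at the aromatic oxidation level, arises in one step from two catalogue compounds. Compound 1 supplies N7, C8 with its benzyl group, C8a and N4; 2 supplies C5, C6 and the aryl group. The demand is regiochemical: the amine nitrogen must end on the ketone carbon and the amide nitrogen on the aldehyde carbon.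

## Other disconnections considered

**Alternative 1:** Both bonds from the bridgehead nitrogen into the five-membered ring, N4–C3 and N4–C8a, are cut, and N7–C6 later. In the forward key step aminoketone A2 would open azlactone A1 at its acyl carbon, and the new amide nitrogen would then condense with the neighbouring amide carbonyl to give imidazolone A3. Removal of the carbamate would let N7 condense with the aryl ketone, and a prototropic shift would move the exocyclic C=C into the ring to reach 13.
- In its favour: three fragments of similar size, C–N bonds made by condensation only, no transition metal and no chlorinating agent. On convergence and freedom from metals it is better than the chosen plan.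
- Equal: redox economy, since the ring-closed successor of A3 is an isomer of 13.
- Against: A2 as the free base self-condenses; A1 is also a Michael acceptor; and the anhydride conditions that make A1 would acylate its phenol, so a protecting group is needed after all. The end-game relies on isomerisation out of a conjugated arylidene imidazolone, through a dihydro stage open to over-oxidation, and it delivers unprotected 13 with no stable resting form comparable to 11.
- Comparison: the step count would be about the same (five to six). Structurally, the chosen plan brings in C2 with its hydrogen already in place, while the alternative must relocate two hydrogens at the end. Mechanistically, one intramolecular acylation stands against two condensations plus a tautomerisation of uncertain driving force.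

**Alternative 2:** The only C–C bond of the pyrazine ring, C8–C8a, is cut, with the five-membered ring coming from a thiohydantoin. In the forward key step KOtBu would turn ketimine A4 into a 2-azaallyl anion whose amino acid α-carbon adds to C8a and expels methanethiolate (6-exo-trig addition–elimination) to give A5. Ester cleavage with decarboxylation, a prototropic shift and hydrogenolysis of the benzyl ethers would follow.
- In its favour: thiohydantoin chemistry is cheap and scalable; phenylalanine supplies N7, C8 and the benzyl group intact; and the C2 side chain enters from an aldehyde late in the sequence. For varying C2 it is better than the chosen plan.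
- Equal: redox neutrality, and use of a chiral-pool amino acid whose stereocentre is erased.
- Against: ketimine formation between a hindered aryl ketone and an amino ester is sluggish. The base may instead deprotonate the C5 methylene, the anion may react through its other terminus, or it may add in conjugate fashion to the arylidene. Three further operations follow the key step, the last ones on the oxygen-sensitive core.
- Comparison: roughly eight to nine steps against six. Making a quaternary carbon by C–C bond formation is mechanistically more demanding than a 5-exo N-acylation. Structurally, the alternative needs an ester at C8 only to remove it again.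

**Alternative 3:** N7–C6 and N4–C8a of the pyrazine are cut. In the forward key step Rh2(O2CC7H15)4 would decompose triazole A6 to an α-imino carbenoid that is captured by the nitrogen of azirine A7; ring opening, 6π-azaelectrocyclisation and loss of the sulfinic acid would give pyrazine A8.
- In its favour: the substituent positions are dictated by the connectivity of A6 and A7, so the pyrazine regiochemistry is unambiguous. On that point it is better than step 1 of the chosen plan. It is also catalytic and mild.
- Equal: no stereochemical issue in either plan.
- Against: A8 carries a carboxylate carbon where 13 needs nitrogen, so hydrolysis and a Curtius rearrangement to amine A9 (via an acyl azide) are required. The whole five-membered ring and the removal of the aryl methyl ether still lie ahead. A6 and A7 each need their own preparation, one of them with a sulfonyl azide.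
- Comparison: it solves in many steps only the half of the problem that step 1 solves in one; well over ten steps against six. Mechanistically it is elegant but rests on two strained or high-energy partners, whereas the chosen plan uses condensations and one cross-coupling.

Key step: step 5

## Route

**Step 1**
Reactants: 1 L-phenylalaninamide; 2 4-(benzyloxy)phenylglyoxal hydrate [1-[4-(benzyloxy)phenyl]-2,2-dihydroxyethan-1-one]
Product: 4 3-benzyl-5-[4-(benzyloxy)phenyl]pyrazin-2(1H)-one, via 3H-pyrazinone tautomer 3 (not isolated)
Conditions: NaOH (aq., 2 equiv), MeOH/THF, −35 °C → rt; then aq. HCl to pH 5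
Reagents that add atoms: none
Why: Jones pyrazinone synthesis: the α-amino amide and the 1,2-dicarbonyl compound condense twice (amine nitrogen on the ketone carbon, amide nitrogen on the aldehyde carbon, the orientation that strongly basic low-temperature conditions are known to favour for arylglyoxals) to give 3, whose C3–H shifts to nitrogen to give aromatic 4 at unchanged oxidation level; the phenylalanine stereocentre is thereby erased and no new one is formed.

**Step 2**
Reactants: 4 3-benzyl-5-[4-(benzyloxy)phenyl]pyrazin-2(1H)-one
Product: 5 3-benzyl-5-[4-(benzyloxy)phenyl]-2-chloropyrazine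
Conditions: POCl3 (3 equiv), PhNEt2 (1 equiv), toluene, 90 °C
Reagents that add atoms: phosphoryl chloride, O=P(Cl)(Cl)Cl
Why: Deoxychlorination of a 2-hydroxyazine: O-phosphorylation of the lactam creates a dichlorophosphate leaving group that chloride displaces by addition–elimination at C2; PhNEt2 buffers the HCl so that the aryl benzyl ether is not cleaved, and no stereocentre is involved.

**Step 3**
Reactants: 5 3-benzyl-5-[4-(benzyloxy)phenyl]-2-chloropyrazine; 6 O-benzyl-L-tyrosine benzyl ester hydrochloride
Product: 7 benzyl N-{3-benzyl-5-[4-(benzyloxy)phenyl]pyrazin-2-yl}-O-benzyl-L-tyrosinate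
Conditions: Pd(OAc)2 (5 mol%), rac-BINAP (7.5 mol%), Cs2CO3 (3 equiv), toluene, 90 °C, Ar
Reagents that add atoms: none
Why: Buchwald–Hartwig amination: zerovalent palladium formed in situ from Pd(OAc)2 and BINAP inserts into the activated C–Cl bond, Cs2CO3 frees the amine of 6 and deprotonates the bound ammonium, and reductive elimination forms the C8a–N1 bond; the weak carbonate base spares the benzyl ester and the benzylated phenol cannot compete as an oxygen nucleophile. Any racemisation at Cα would be harmless because step 5 destroys this centre.

**Step 4**
Reactants: 7 benzyl N-{3-benzyl-5-[4-(benzyloxy)phenyl]pyrazin-2-yl}-O-benzyl-L-tyrosinate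
Product: 8 N-[3-benzyl-5-(4-hydroxyphenyl)pyrazin-2-yl]-L-tyrosine
Conditions: H2 (1 atm), Pd/C (10 wt% Pd, 10 mol%), THF/MeOH (1:1), rt
Reagents that add atoms: none
Why: Catalytic hydrogenolysis cleaves the two aryl benzyl ethers and the benzyl ester in one neutral operation whose only by-product is toluene; the benzyl group at C8 is C–C bound, the aromatic pyrazine is not reduced at 1 atm, and no C–halogen bond remains to be lost.

**Step 5**
Reactants: 8 N-[3-benzyl-5-(4-hydroxyphenyl)pyrazin-2-yl]-L-tyrosine
Product: 11 2-(4-acetoxybenzyl)-6-(4-acetoxyphenyl)-8-benzylimidazo[1,2-a]pyrazin-3-yl acetate, via mixed acetic anhydride 9 (not isolated), via 2H-imidazopyrazinone 10 (not isolated)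
Conditions: Ac2O (8 equiv), pyridine (6 equiv), degassed THF, Ar, 0 → 45 °C
Reagents that add atoms: acetic anhydride, CC(=O)OC(C)=O
Why: Pyridine and Ac2O acetylate the two phenols and convert the carboxyl group into mixed anhydride 9. In 9 the tyrosine nitrogen and ring nitrogen N4 form an amidine whose ring nitrogen holds the more available lone pair; it sits five atoms from the activated carbonyl and attacks it in a 5-exo-trig addition–elimination that expels acetate and forms N4–C3, the only ring closure of the step. Loss of the N–H proton gives neutral 2H-imidazopyrazinone 10, already at the oxidation level of 13. C2–H of 10, flanked by the lactam carbonyl and the C=N bond, is acidic; enolisation gives an aromatic ten-π-electron imidazo[1,2-a]pyrazin-3-ol that is O-acetylated to air-stable 11. No stereocentre is created: the tyrosine centre becomes sp2, so no controlling element is needed. The selectivity required is acylation of N4 in preference to the exocyclic nitrogen and to a second molecule; the exocyclic nitrogen is α-branched and its lone pair is delocalised into the electron-poor pyrazine, closure at N4 is intramolecular and geometrically ideal, and distal N7 cannot reach the carbonyl. The closest known reaction type is the cyclodehydration of N-(azin-2-yl) α-amino acids with anhydrides or carbodiimides to fused imidazol-3-ones and their O-acyl derivatives. Oxygen is excluded because the enolate of 10 is the species that would otherwise capture O2.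

**Step 6**
Reactants: 11 2-(4-acetoxybenzyl)-6-(4-acetoxyphenyl)-8-benzylimidazo[1,2-a]pyrazin-3-yl acetate
Product: 13 coelenterazine [8-benzyl-2-(4-hydroxybenzyl)-6-(4-hydroxyphenyl)imidazo[1,2-a]pyrazin-3(7H)-one], via 3-hydroxy tautomer 12 (not isolated)
Conditions: HCl (37% aq., cat.), degassed EtOH, Ar, 50 °C; evaporate, triturate under Ar
Reagents that add atoms: none
Why: Acid-catalysed transesterification (ethanolysis) removes the enol acetate and both aryl acetates as ethyl acetate; the freed 3-hydroxy form 12 tautomerises to 13, which stays protonated and under argon so that the oxygen-sensitive anion never forms. HCl acts as catalyst and leaves with the solvent, and no stereocentre is present.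

## Compound list

1 | L-phenylalaninamide | N[C@@H](Cc1ccccc1)C(N)=O | starting material
2 | 4-(benzyloxy)phenylglyoxal hydrate, 1-[4-(benzyloxy)phenyl]-2,2-dihydroxyethan-1-one | OC(O)C(=O)c1ccc(OCc2ccccc2)cc1 | starting material
3 | (3S)-3-benzyl-5-[4-(benzyloxy)phenyl]pyrazin-2(3H)-one | O=C1N=CC(c2ccc(OCc3ccccc3)cc2)=N[C@H]1Cc1ccccc1 | intermediate
4 | 3-benzyl-5-[4-(benzyloxy)phenyl]pyrazin-2(1H)-one | O=c1[nH]cc(-c2ccc(OCc3ccccc3)cc2)nc1Cc1ccccc1 | intermediate
5 | 3-benzyl-5-[4-(benzyloxy)phenyl]-2-chloropyrazine | Clc1ncc(-c2ccc(OCc3ccccc3)cc2)nc1Cc1ccccc1 | intermediate
6 | O-benzyl-L-tyrosine benzyl ester hydrochloride | Cl.N[C@@H](Cc1ccc(OCc2ccccc2)cc1)C(=O)OCc1ccccc1 | starting material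
7 | benzyl N-{3-benzyl-5-[4-(benzyloxy)phenyl]pyrazin-2-yl}-O-benzyl-L-tyrosinate | O=C(OCc1ccccc1)[C@H](Cc1ccc(OCc2ccccc2)cc1)Nc1ncc(-c2ccc(OCc3ccccc3)cc2)nc1Cc1ccccc1 | intermediate
8 | N-[3-benzyl-5-(4-hydroxyphenyl)pyrazin-2-yl]-L-tyrosine | OC(=O)[C@H](Cc1ccc(O)cc1)Nc1ncc(-c2ccc(O)cc2)nc1Cc1ccccc1 | intermediate
9 | acetic N-[5-(4-acetoxyphenyl)-3-benzylpyrazin-2-yl]-O-acetyl-L-tyrosine anhydride | CC(=O)OC(=O)[C@H](Cc1ccc(OC(C)=O)cc1)Nc1ncc(-c2ccc(OC(C)=O)cc2)nc1Cc1ccccc1 | intermediate
10 | (2S)-2-(4-acetoxybenzyl)-6-(4-acetoxyphenyl)-8-benzylimidazo[1,2-a]pyrazin-3(2H)-one (configurationally labile) | CC(=O)Oc1ccc(C[C@@H]2N=C3C(Cc4ccccc4)=NC(c4ccc(OC(C)=O)cc4)=CN3C2=O)cc1 | intermediate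
11 | 2-(4-acetoxybenzyl)-6-(4-acetoxyphenyl)-8-benzylimidazo[1,2-a]pyrazin-3-yl acetate | CC(=O)Oc1ccc(Cc2nc3c(Cc4ccccc4)nc(-c4ccc(OC(C)=O)cc4)cn3c2OC(C)=O)cc1 | intermediate
12 | 8-benzyl-2-(4-hydroxybenzyl)-6-(4-hydroxyphenyl)imidazo[1,2-a]pyrazin-3-ol | Oc1ccc(Cc2nc3c(Cc4ccccc4)nc(-c4ccc(O)cc4)cn3c2O)cc1 | intermediate
13 | coelenterazine, 8-benzyl-2-(4-hydroxybenzyl)-6-(4-hydroxyphenyl)imidazo[1,2-a]pyrazin-3(7H)-one | O=c1c(Cc2ccc(O)cc2)nc2c(Cc3ccccc3)[nH]c(-c3ccc(O)cc3)cn1-2 | target

## Step count and risk

Total step count: 6. Longest linear sequence: 6 steps (from 1 or 2 to 13); 6 enters as a purchased partner in step 3.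

**Step 5 (key step).** Most likely to go wrong: acetyl transfer to the exocyclic nitrogen competing with ring closure, and autoxidation of the transient enol before it is capped. The fallback sets out from 8 and comes back at 11, and no compound outside the list arises (F0). It separates ring closure from acetylation. Compound 8 would be treated with N,N'-dicyclohexylcarbodiimide in degassed pyridine under argon, a known dehydrative closure for N-pyrazinyl amino acids. The O-acylisourea can only be attacked intramolecularly by N4, and no acetyl donor is present while an N–H still exists. Once the ring is closed (13 in solution), Ac2O is added to the same flask to acetylate the three hydroxyl groups, giving 11.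

**Step 3.** Most likely to go wrong: slow C–N reductive elimination with the hindered α-branched amine, deactivation of the catalyst by chelation to the aminopyrazine product, and self-condensation of the free amino ester on heating. The fallback sets out from 5 and comes back at 8. It is an Ullmann-type coupling of the unprotected amino acid. Compound 5 and commercial O-benzyl-L-tyrosine with CuI (10 mol%) and K2CO3 in DMA at 90 °C, where the α-amino carboxylate itself chelates monovalent copper and accelerates N-arylation, should give N-{3-benzyl-5-[4-(benzyloxy)phenyl]pyrazin-2-yl}-O-benzyl-L-tyrosine F1. Hydrogenolysis (H2, Pd/C) of its two benzyl ethers then gives 8.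

**Step 1.** Most likely to go wrong: erosion of regiocontrol (the amine nitrogen condensing at the aldehyde carbon, which leads to the 3,6-substitution pattern) and base-induced self-destruction of the glyoxal. The fallback sets out from 1 and comes back at 4. Compound 1 is condensed with glyoxal itself under the same Jones conditions, where no regiochemical question exists, to give 3-benzylpyrazin-2(1H)-one F2. NBS in DMF at 0 °C brominates C5, the β-carbon of the ring enamide and the only activated free position, to give 3-benzyl-5-bromopyrazin-2(1H)-one F3. Suzuki–Miyaura coupling with 4-(benzyloxy)phenylboronic acid (Pd(dppf)Cl2, K2CO3, dioxane/H2O, 90 °C) then gives 4.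

**Step 4.** Most likely to go wrong: stalling of the hydrogenolysis through poisoning of the catalyst surface by the chelating aminopyrazine, and precipitation of partly debenzylated material. The fallback sets out from 7 and comes back at 8, and no compound outside the list arises (F0). It is a non-reductive Lewis-acid debenzylation with BCl3 and pentamethylbenzene as cation scavenger in CH2Cl2 at −78 → 0 °C. Both ethers and the ester are cleaved by ionisation, the benzyl cations are captured by the scavenger and not by the electron-rich phenols, and aqueous work-up releases 8.

**Step 6.** Most likely to go wrong: autoxidation of the liberated luciferin during solvolysis and isolation, and incomplete ethanolysis of the aryl acetates. The fallback sets out from 8 and comes back at 13. It replaces the acetate trap by a benzyl carbonate so that the final unmasking is reductive. Compound 8 with benzyl chloroformate (5 equiv) and pyridine in degassed THF under argon (mixed carbonic anhydride activation, the same N4–C3 closure, then O-acylation) should give benzyl 8-benzyl-2-(4-{[(benzyloxy)carbonyl]oxy}benzyl)-6-(4-{[(benzyloxy)carbonyl]oxy}phenyl)imidazo[1,2-a]pyrazin-3-yl carbonate F4. H2 and Pd/C in EtOAc then cleave the three carbonates under an oxygen-free, reducing atmosphere, leaving only toluene and CO2, and filtration under argon gives 13.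

## Further compounds

F0 | step 5 | none | none
F1 | step 3 | N-{3-benzyl-5-[4-(benzyloxy)phenyl]pyrazin-2-yl}-O-benzyl-L-tyrosine | OC(=O)[C@H](Cc1ccc(OCc2ccccc2)cc1)Nc1ncc(-c2ccc(OCc3ccccc3)cc2)nc1Cc1ccccc1
F2 | step 1 | 3-benzylpyrazin-2(1H)-one | O=c1[nH]ccnc1Cc1ccccc1
F3 | step 1 | 3-benzyl-5-bromopyrazin-2(1H)-one | O=c1[nH]cc(Br)nc1Cc1ccccc1
F0 | step 4 | none | none
F4 | step 6 | benzyl 8-benzyl-2-(4-{[(benzyloxy)carbonyl]oxy}benzyl)-6-(4-{[(benzyloxy)carbonyl]oxy}phenyl)imidazo[1,2-a]pyrazin-3-yl carbonate | O=C(OCc1ccccc1)Oc1ccc(Cc2nc3c(Cc4ccccc4)nc(-c4ccc(OC(=O)OCc5ccccc5)cc4)cn3c2OC(=O)OCc2ccccc2)cc1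
A1 | alternative 1 | tert-butyl N-{(1S)-1-[(4Z)-4-(4-hydroxybenzylidene)-5-oxo-4,5-dihydro-1,3-oxazol-2-yl]-2-phenylethyl}carbamate | CC(C)(C)OC(=O)N[C@@H](Cc1ccccc1)C1=N/C(=C\c2ccc(O)cc2)C(=O)O1
A2 | alternative 1 | 2-amino-1-(4-hydroxyphenyl)ethan-1-one | NCC(=O)c1ccc(O)cc1
A3 | alternative 1 | tert-butyl N-{(1S)-1-[(4Z)-4-(4-hydroxybenzylidene)-1-[2-(4-hydroxyphenyl)-2-oxoethyl]-5-oxo-4,5-dihydro-1H-imidazol-2-yl]-2-phenylethyl}carbamate | CC(C)(C)OC(=O)N[C@@H](Cc1ccccc1)C1=N/C(=C\c2ccc(O)cc2)C(=O)N1CC(=O)c1ccc(O)cc1
A4 | alternative 2 | tert-butyl N-{1-[4-(benzyloxy)phenyl]-2-[(4Z)-4-[4-(benzyloxy)benzylidene]-2-(methylsulfanyl)-5-oxo-4,5-dihydro-1H-imidazol-1-yl]ethylidene}-L-phenylalaninate | CSC1=N/C(=C\c2ccc(OCc3ccccc3)cc2)C(=O)N1CC(=N[C@@H](Cc1ccccc1)C(=O)OC(C)(C)C)c1ccc(OCc2ccccc2)cc1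
A5 | alternative 2 | tert-butyl (2Z)-8-benzyl-2-[4-(benzyloxy)benzylidene]-6-[4-(benzyloxy)phenyl]-3-oxo-2,3,5,8-tetrahydroimidazo[1,2-a]pyrazine-8-carboxylate (racemic at C8) | CC(C)(C)OC(=O)C1(Cc2ccccc2)N=C(c2ccc(OCc3ccccc3)cc2)CN2C(=O)/C(=C/c3ccc(OCc4ccccc4)cc3)N=C12
A6 | alternative 3 | 4-(4-methoxyphenyl)-1-(4-methylbenzenesulfonyl)-1H-1,2,3-triazole | COc1ccc(cc1)-c1cn(nn1)S(=O)(=O)c1ccc(C)cc1
A7 | alternative 3 | methyl 3-benzyl-2H-azirine-2-carboxylate (racemic) | COC(=O)C1N=C1Cc1ccccc1
A8 | alternative 3 | methyl 3-benzyl-5-(4-methoxyphenyl)pyrazine-2-carboxylate | COC(=O)c1ncc(-c2ccc(OC)cc2)nc1Cc1ccccc1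
A9 | alternative 3 | 3-benzyl-5-(4-methoxyphenyl)pyrazin-2-amine | Nc1ncc(-c2ccc(OC)cc2)nc1Cc1ccccc1
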